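**Plan**
- Retrosynthesis: the two benzyl groups of ring B and the O-methyl on C4 of ring A are removed first. Ring A is then cut at C1–C2 and C5–C6 into a four-carbon diene (C2–C5) and the but-2-ynoate ester of the ring B phenol (C1, C6, the C6 methyl and the depside carbonyl).
- Feature used: ring A (C1 carbonyl, C2 OMe, C3 Me, C4 O, C5 H, C6 Me) is a 1,3-dioxygenated arene whose ester-bearing C1 lies between the C2 methoxy and the C6 methyl. This maps atom for atom onto a 1,1-dimethoxy-2-methyl-3-silyloxybutadiene plus a MeC≡C–CO2Ar unit, so the crowded depside ester is made while its acid is still unhindered but-2-ynoic acid.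
- Forward: diene from trimethyl orthopropionate (steps 1–4); ring B phenol from methyl 2,4-dihydroxy-3,6-dimethylbenzoate and its butynoate (steps 5–9); ring A built on the ester by cycloaddition and loss of methanol (step 10); O-methylation and hydrogenolysis (steps 11–12).
- Stereochemistry: the target has no stereocentre; only regiochemistry (cycloaddition; O4 versus O2 of ring B) has to be controlled.

Key step: step 10

Remark: bromide 2 has one stereocentre and is used as the racemate; the centre disappears in step 2.

**Route**

Step 1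
Reactants: 1 trimethyl orthopropionate (1,1,1-trimethoxypropane)
Product: 2 2-bromo-1,1,1-trimethoxypropane (racemic)
Conditions: Br2 (1.0 equiv), pyridine (1.1 equiv), 0 °C to rt; filter, distil under reduced pressure
Reagents that add atoms: bromine, BrBr
Why: α-Bromination of an orthoester, which reacts at its only enolisable carbon through the ketene acetal/dimethoxycarbenium equilibrium, while pyridine binds the HBr that would otherwise cleave the orthoester to methyl 2-bromopropanoate.

Step 2
Reactants: 2 2-bromo-1,1,1-trimethoxypropane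
Product: 3 1,1-dimethoxyprop-1-ene (methylketene dimethyl acetal)
Conditions: Na sand (2.1 equiv), cyclohexane, reflux, argon; filter, fractional distillation
Reagents that add atoms: none
Why: Boord-type reductive β-elimination, in which sodium reduces the C–Br bond and the carbanion expels a β-methoxide, so that only the 1,1-dimethoxyalkene can form (the classical route from α-bromo orthoesters to alkylketene acetals).

Step 3
Reactants: 3 1,1-dimethoxyprop-1-ene; 4 acetyl chloride
Product: 5 4,4-dimethoxy-3-methylbut-3-en-2-one
Conditions: Et3N (1.2 equiv), Et2O, 0 °C to rt; filter, distil under reduced pressure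
Reagents that add atoms: none
Why: C-Acylation of a ketene acetal, in which the nucleophilic β-carbon of 3 attacks the acid chloride and triethylamine removes the α-proton of the dimethoxycarbenium intermediate before chloride can demethylate it, giving the push–pull acylketene acetal.

Step 4
Reactants: 5 4,4-dimethoxy-3-methylbut-3-en-2-one
Product: 7 1,1-dimethoxy-2-methyl-3-(trimethylsilyloxy)buta-1,3-diene, via lithium dienolate 6 (not isolated)
Conditions: LiN(i-Pr)2 (LDA, 1.1 equiv), THF, −78 °C; Me3SiCl (1.2 equiv), −78 °C to rt; pentane, filter, bulb-to-bulb distillation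
Reagents that add atoms: chlorotrimethylsilane, C[Si](C)(C)Cl
Why: Kinetic enolisation and O-silylation, the standard entry to electron-rich 2-silyloxydienes, works here because the acetyl CH3 carries the only acidic protons of 5 and the hard silicon electrophile traps the cross-conjugated enolate on oxygen.

Step 5
Reactants: 8 methyl 2,4-dihydroxy-3,6-dimethylbenzoate
Product: 9 methyl 2-hydroxy-4-[(4-methoxybenzyl)oxy]-3,6-dimethylbenzoate
Conditions: 4-methoxybenzyl chloride (1.05 equiv), K2CO3 (1.5 equiv), acetone, reflux
Reagents that add atoms: 4-methoxybenzyl chloride, COc1ccc(CCl)cc1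
Why: Regioselective Williamson etherification, since the 4-OH is the more acidic and unhindered phenol whereas the 2-OH is held in a hydrogen bond to the ester carbonyl, so one equivalent of halide should alkylate O4 only.

Step 6
Reactants: 9 methyl 2-hydroxy-4-[(4-methoxybenzyl)oxy]-3,6-dimethylbenzoate
Product: 11 2-hydroxy-4-[(4-methoxybenzyl)oxy]-3,6-dimethylbenzoic acid, via dipotassium salt 10 (not isolated)
Conditions: KOH (5 equiv), DMSO/H2O 4:1, 80 °C; then cold 1 M HCl to pH 3
Reagents that add atoms: potassium hydroxide, [K+].[OH-]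
Why: Saponification of a di-ortho-substituted benzoate by poorly solvated hydroxide in aqueous DMSO, under which the 4-methoxybenzyl ether is inert, with cold acidification to avoid decarboxylation of the electron-rich salicylic acid.

Step 7
Reactants: 11 2-hydroxy-4-[(4-methoxybenzyl)oxy]-3,6-dimethylbenzoic acid
Product: 12 benzyl 2-(benzyloxy)-4-[(4-methoxybenzyl)oxy]-3,6-dimethylbenzoate
Conditions: BnBr (2.5 equiv), K2CO3 (3 equiv), DMF, 60 °C
Reagents that add atoms: benzyl bromide, BrCc1ccccc1
Why: Double Williamson-type O-alkylation, in which the carboxylate is benzylated first and the then chelated 2-phenoxide second under forcing DMF conditions, installing in one operation the two groups that hydrogenolysis later removes together.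

Step 8
Reactants: 12 benzyl 2-(benzyloxy)-4-[(4-methoxybenzyl)oxy]-3,6-dimethylbenzoate
Product: 13 benzyl 2-(benzyloxy)-4-hydroxy-3,6-dimethylbenzoate
Conditions: CF3CO2H (10 vol%), anisole (5 equiv), CH2Cl2, 0 °C to rt
Reagents that add atoms: none
Why: Acidolytic cleavage of a 4-methoxybenzyl aryl ether by SN1 ionisation to the stabilised 4-methoxybenzyl cation, which anisole traps, under conditions that the unactivated benzyl ether and benzyl ester should survive.

Step 9
Reactants: 13 benzyl 2-(benzyloxy)-4-hydroxy-3,6-dimethylbenzoate; 14 but-2-ynoic acid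
Product: 16 benzyl 2-(benzyloxy)-4-(but-2-ynoyloxy)-3,6-dimethylbenzoate, via O-acylisourea 15 (not isolated)
Conditions: DCC (1.3 equiv), DMAP (5 mol%), CH2Cl2, −10 to 0 °C
Reagents that add atoms: none
Why: Steglich esterification of an unhindered acid, so the depside C–O bond is made as a simple aryl ester before C1 of ring A has its two ortho substituents, with low temperature and little DMAP to suppress addition to the triple bond.

Step 10
Reactants: 16 benzyl 2-(benzyloxy)-4-(but-2-ynoyloxy)-3,6-dimethylbenzoate; 7 1,1-dimethoxy-2-methyl-3-(trimethylsilyloxy)buta-1,3-diene (3 equiv)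
Product: 19 benzyl 2-(benzyloxy)-4-(4-hydroxy-2-methoxy-3,6-dimethylbenzoyloxy)-3,6-dimethylbenzoate, via cyclohexadiene ketal cycloadduct 17 (not isolated), via aryl trimethylsilyl ether 18 (not isolated)
Conditions: toluene, 110 °C, sealed tube, argon; then 1 M HCl, THF, 0 °C to rt
Reagents that add atoms: none
Why: The mechanism is a thermal, concerted but asynchronous (4+2) cycloaddition in which the CH2 terminus of the diene, the site of its largest HOMO coefficient, bonds first to the methyl-bearing β-carbon of the ynoate and the dimethoxy-substituted terminus then bonds to the ester-bearing α-carbon; the 1,4-cyclohexadiene 17 loses methanol by 1,4-elimination between its ketal carbon (C2) and its CH2 (C5) to give arene 18, whose silyl ether is hydrolysed on acidic work-up. The closest known reaction type is the Diels–Alder benzannulation of 1,1-dialkoxy-3-silyloxybutadienes with alkynoates to 4-hydroxy-2-alkoxybenzoates, which has also been run on macrocyclic ynoates. Ring A is closed in the intermolecular (4+2) mode, four ring atoms coming from the diene and two from the alkyne, with C1–C2 and C5–C6 as the new bonds. No stereocentre is created, because the two sp3 ring carbons of 17 are not stereogenic and become aromatic. The step needs regioselectivity, which the matched polarisation of the three oxygen donors of the diene and the acceptor aryl ester secures (an aryl ester also lowers the ynoate LUMO more than an alkyl ester), and chemoselectivity, which the absence of acidic protons in 16 (benzyl ether at O2, benzyl ester) secures by sparing the acid-sensitive ketene acetal.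

Step 11
Reactants: 19 benzyl 2-(benzyloxy)-4-(4-hydroxy-2-methoxy-3,6-dimethylbenzoyloxy)-3,6-dimethylbenzoate
Product: 20 benzyl 2-(benzyloxy)-4-(2,4-dimethoxy-3,6-dimethylbenzoyloxy)-3,6-dimethylbenzoate
Conditions: MeI (3 equiv), K2CO3 (2 equiv), acetone, 40 °C
Reagents that add atoms: iodomethane, CI
Why: Williamson O-methylation of the only free phenol, under which the hindered diaryl ester and the benzyl ester should not be attacked by K2CO3 in acetone.

Step 12
Reactants: 20 benzyl 2-(benzyloxy)-4-(2,4-dimethoxy-3,6-dimethylbenzoyloxy)-3,6-dimethylbenzoate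
Product: 21 diffractaic acid, 4-(2,4-dimethoxy-3,6-dimethylbenzoyloxy)-2-hydroxy-3,6-dimethylbenzoic acid
Conditions: H2 (1 atm), 10% Pd/C, EtOAc, rt
Reagents that add atoms: none
Why: Catalytic hydrogenolysis cleaves the two benzylic C–O bonds (ether and ester) and frees the 2-OH and CO2H of ring B, while the aryl ester and the methyl ethers are inert and no other reducible group is present.

**Compound list**

1 | trimethyl orthopropionate (1,1,1-trimethoxypropane) | CCC(OC)(OC)OC | starting material
2 | 2-bromo-1,1,1-trimethoxypropane (racemic) | CC(Br)C(OC)(OC)OC | intermediate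
3 | 1,1-dimethoxyprop-1-ene | CC=C(OC)OC | intermediate
4 | acetyl chloride | CC(=O)Cl | starting material
5 | 4,4-dimethoxy-3-methylbut-3-en-2-one | CC(=O)C(C)=C(OC)OC | intermediate
6 | lithium 4,4-dimethoxy-3-methylbuta-1,3-dien-2-olate (not isolated) | COC(OC)=C(C)C(=C)O[Li] | intermediate
7 | 1,1-dimethoxy-2-methyl-3-(trimethylsilyloxy)buta-1,3-diene | COC(OC)=C(C)C(=C)O[Si](C)(C)C | intermediate
8 | methyl 2,4-dihydroxy-3,6-dimethylbenzoate | COC(=O)c1c(C)cc(O)c(C)c1O | starting material
9 | methyl 2-hydroxy-4-[(4-methoxybenzyl)oxy]-3,6-dimethylbenzoate | COC(=O)c1c(C)cc(OCc2ccc(OC)cc2)c(C)c1O | intermediate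
10 | dipotassium 4-[(4-methoxybenzyl)oxy]-3,6-dimethyl-2-oxidobenzoate (not isolated) | COc1ccc(COc2cc(C)c(C(=O)[O-])c([O-])c2C)cc1.[K+].[K+] | intermediate
11 | 2-hydroxy-4-[(4-methoxybenzyl)oxy]-3,6-dimethylbenzoic acid | COc1ccc(COc2cc(C)c(C(=O)O)c(O)c2C)cc1 | intermediate
12 | benzyl 2-(benzyloxy)-4-[(4-methoxybenzyl)oxy]-3,6-dimethylbenzoate | COc1ccc(COc2cc(C)c(C(=O)OCc3ccccc3)c(OCc3ccccc3)c2C)cc1 | intermediate
13 | benzyl 2-(benzyloxy)-4-hydroxy-3,6-dimethylbenzoate | Cc1cc(O)c(C)c(OCc2ccccc2)c1C(=O)OCc1ccccc1 | intermediate
14 | but-2-ynoic acid | CC#CC(=O)O | starting material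
15 | O-(but-2-ynoyl)-N,N'-dicyclohexylisourea (not isolated) | CC#CC(=O)OC(=NC1CCCCC1)NC1CCCCC1 | intermediate
16 | benzyl 2-(benzyloxy)-4-(but-2-ynoyloxy)-3,6-dimethylbenzoate | CC#CC(=O)Oc1cc(C)c(C(=O)OCc2ccccc2)c(OCc2ccccc2)c1C | intermediate
17 | benzyl 2-(benzyloxy)-4-{[6,6-dimethoxy-2,5-dimethyl-4-(trimethylsilyloxy)cyclohexa-1,4-diene-1-carbonyl]oxy}-3,6-dimethylbenzoate (not isolated) | COC1(OC)C(C)=C(O[Si](C)(C)C)CC(C)=C1C(=O)Oc1cc(C)c(C(=O)OCc2ccccc2)c(OCc2ccccc2)c1C | intermediate
18 | benzyl 2-(benzyloxy)-4-{[2-methoxy-3,6-dimethyl-4-(trimethylsilyloxy)benzoyl]oxy}-3,6-dimethylbenzoate (not isolated) | COc1c(C)c(O[Si](C)(C)C)cc(C)c1C(=O)Oc1cc(C)c(C(=O)OCc2ccccc2)c(OCc2ccccc2)c1C | intermediate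
19 | benzyl 2-(benzyloxy)-4-(4-hydroxy-2-methoxy-3,6-dimethylbenzoyloxy)-3,6-dimethylbenzoate | Cc1cc(O)c(C)c(OC)c1C(=O)Oc1cc(C)c(C(=O)OCc2ccccc2)c(OCc2ccccc2)c1C | intermediate
20 | benzyl 2-(benzyloxy)-4-(2,4-dimethoxy-3,6-dimethylbenzoyloxy)-3,6-dimethylbenzoate | COc1cc(C)c(C(=O)Oc2cc(C)c(C(=O)OCc3ccccc3)c(OCc3ccccc3)c2C)c(OC)c1C | intermediate
21 | diffractaic acid | COc1cc(C)c(C(=O)Oc2cc(C)c(C(=O)O)c(O)c2C)c(OC)c1C | target

**Step count and risks**

Total: 12 steps. Longest linear sequence: 8 steps (steps 5–12, from methyl 2,4-dihydroxy-3,6-dimethylbenzoate); the diene branch (steps 1–4) joins at step 10.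

Steps most likely to fail:

1. Step 10. The cycloaddition may be too slow at temperatures the diene tolerates, so that hydrolysis, silyl transfer or polymerisation of the diene outruns ring formation; the ketal may also hydrolyse on work-up instead of losing methanol. The fallback gives up the cycloaddition and makes the depside bond last. It sets out from 8: both phenols are methylated (MeI, K2CO3, DMF, 60 °C) to methyl 2,4-dimethoxy-3,6-dimethylbenzoate F1, which is saponified (KOH, DMSO/H2O, 100 °C) to 2,4-dimethoxy-3,6-dimethylbenzoic acid F2. Activation with trifluoroacetic anhydride in toluene as 2,4-dimethoxy-3,6-dimethylbenzoic trifluoroacetic anhydride F3 and acylation of phenol 13 should give 20, where the route is rejoined.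

2. Step 4. The amide base may attack the ketene acetal carbon in conjugate fashion, and the diene may lose its silyl group or hydrolyse during isolation. The fallback uses another diene, whose ketal carbon carries one methoxy and one silyloxy group, and sets out from 16. Commercial methyl 2-methyl-3-oxobutanoate is converted with Me3SiCl/Et3N into methyl 2-methyl-3-(trimethylsilyloxy)but-2-enoate F4 and then with LiN(i-Pr)2/Me3SiCl into 1-methoxy-2-methyl-1,3-bis(trimethylsilyloxy)buta-1,3-diene F5. Heated with 16 in toluene, this diene should give the cycloadduct benzyl 2-(benzyloxy)-4-{[6-methoxy-2,5-dimethyl-4,6-bis(trimethylsilyloxy)cyclohexa-1,4-diene-1-carbonyl]oxy}-3,6-dimethylbenzoate F6. Loss of methanol should lead to benzyl 2-(benzyloxy)-4-{[3,6-dimethyl-2,4-bis(trimethylsilyloxy)benzoyl]oxy}-3,6-dimethylbenzoate F7, and acidic work-up to benzyl 2-(benzyloxy)-4-(2,4-dihydroxy-3,6-dimethylbenzoyloxy)-3,6-dimethylbenzoate F8. Methylation of both phenols (MeI, K2CO3, DMF, 50 °C) returns to 20; any material that has lost silanol instead is 19 and converges at the same point.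

3. Step 2. Reduction on the sodium surface may stall, the sodium methoxide formed may oligomerise the ketene acetal, and the volatile, moisture-sensitive product may be lost on distillation. The fallback replaces the reductive elimination by a halogen-free elimination and sets out from 1: heating 1 with a catalytic amount of Al(OCH3)3 while methanol is distilled off through a column (dealcoholation of an orthoester to its ketene acetal) should lead directly to 3. This fallback makes no new compound (F0).

**Further compounds**

F1 | step 10 | methyl 2,4-dimethoxy-3,6-dimethylbenzoate | COC(=O)c1c(C)cc(OC)c(C)c1OC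
F2 | step 10 | 2,4-dimethoxy-3,6-dimethylbenzoic acid | COc1cc(C)c(C(=O)O)c(OC)c1C
F3 | step 10 | 2,4-dimethoxy-3,6-dimethylbenzoic trifluoroacetic anhydride | COc1cc(C)c(C(=O)OC(=O)C(F)(F)F)c(OC)c1C
F4 | step 4 | methyl 2-methyl-3-(trimethylsilyloxy)but-2-enoate (E/Z mixture) | COC(=O)C(C)=C(C)O[Si](C)(C)C
F5 | step 4 | 1-methoxy-2-methyl-1,3-bis(trimethylsilyloxy)buta-1,3-diene (E/Z mixture) | COC(O[Si](C)(C)C)=C(C)C(=C)O[Si](C)(C)C
F6 | step 4 | benzyl 2-(benzyloxy)-4-{[6-methoxy-2,5-dimethyl-4,6-bis(trimethylsilyloxy)cyclohexa-1,4-diene-1-carbonyl]oxy}-3,6-dimethylbenzoate (racemic) | COC1(O[Si](C)(C)C)C(C)=C(O[Si](C)(C)C)CC(C)=C1C(=O)Oc1cc(C)c(C(=O)OCc2ccccc2)c(OCc2ccccc2)c1C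
F7 | step 4 | benzyl 2-(benzyloxy)-4-{[3,6-dimethyl-2,4-bis(trimethylsilyloxy)benzoyl]oxy}-3,6-dimethylbenzoate | Cc1cc(O[Si](C)(C)C)c(C)c(O[Si](C)(C)C)c1C(=O)Oc1cc(C)c(C(=O)OCc2ccccc2)c(OCc2ccccc2)c1C
F8 | step 4 | benzyl 2-(benzyloxy)-4-(2,4-dihydroxy-3,6-dimethylbenzoyloxy)-3,6-dimethylbenzoate | Cc1cc(O)c(C)c(O)c1C(=O)Oc1cc(C)c(C(=O)OCc2ccccc2)c(OCc2ccccc2)c1C
F0 | step 2 | none | none
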